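# Proposed total synthesis of CNP0230565.9 through a ring-closing nitrile oxide cycloaddition

Germacrane numbering is used throughout: ring carbons C1–C10, lactone carbons C11 (α), C12 (carbonyl) and C13 (exocyclic methylene), methyls C14 (on C10) and C15 (on C4). The target is compound 33.

## The problem

Compound 33 is a germacranolide in which a ten-membered carbocycle (C1–C10) is trans-fused across C6–C7 to an α-methylene-γ-butyrolactone whose ring oxygen sits on C6, and closing that strained medium ring with the lactone already attached is the central difficulty. The carbocycle holds a cross-conjugated dienone made of an E C1=C10 alkene, the C2 ketone and a Z C3=C4 alkene; the E alkene must be fixed before the ring exists, and the Z alkene must come out of the ring-forming or unmasking chemistry. Four contiguous stereocentres (C5 R with the free hydroxyl, C6 S, C7 R, C8 S with the angelate) stand in 5,6-anti, 6,7-trans and 7,8-anti relationships. Nothing precedes C5 and C6, so they need reagent control; after that C6 can direct C7, and a ring-locked allylmetal geometry can relay to C8 through a chair transition state. The methylene lactone (conjugate addition), the angelate (isomerisation to the tiglate) and the dienone with its γ-hydroxyl (base, nucleophiles) rule out strong bases, hydrides and organolithium reagents once they are present. The enabling feature is the 1,3 relationship of the C2 carbonyl and the methyl-bearing C4: formal hydration of C3=C4 gives a β-hydroxy ketone, the retron of an isoxazoline that arises from a nitrile oxide at C2 and an isopropenyl group (C3H2=C4–C15) on C5.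

## Retrosynthesis

**Unmasking (33 ⇐ 32 ⇐ 30 ⇐ 28).** The C5 silyl ether of 32 is the last protecting group. The C3=C4 π bond of 32 is traced to the tertiary aldol 30, and the C2 carbonyl and C4 hydroxyl of 30 to the N–O bond of isoxazoline 28. This keeps the dienone masked until the ring exists. The forward reactions must be non-basic and must deliver the ring-cis enone.

**Ring closure (28 ⇐ 25).** The C2–C3 and O–C4 bonds are cut together, giving seco oxime 25 by way of nitrile oxide 27. A cut at C1=C10 or C3=C4 would demand a stereodefined olefination inside a medium ring; a cut at C7–C8 would put the macrocyclisation in the step that also sets two stereocentres. The chosen cut asks only for a neutral pericyclic event between two groups that are inert until the last moment. The precursor is monocyclic and carries all four stereocentres. The forward reaction must beat dimerisation and must place oxygen on C4.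

**Side-arm adjustment (25 ⇐ 24 ⇐ 23 ⇐ 22 ⇐ 19 + 20).** The oxime comes from enal 24, the enal from allylic alcohol 23, and 23 from 4-methoxybenzyl ether 22. The C8–O acyl bond is cut to alcohol 19 and angelic acid 20. The angelate goes on early, while C8 is the only free hydroxyl. The later steps (DDQ, MnO2, buffered hydroxylamine) are chosen so as not to isomerise it.

**Lactone to arm (19 ⇐ 9 + 17).** The C7–C8 bond is cut to allylic bromide 9 and β,γ-unsaturated aldehyde 17. A Barbier allylation creates C7, C8 and the exocyclic methylene in one step from two fragments of similar size. It must be 6,7-trans and 7,8-anti, and it must not let the lactone migrate to O8.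

**Butenolide (9 ⇐ 8 ⇐ 7 ⇐ 4 + 5; 4 ⇐ 3 ⇐ 1).** The C5–C6 bond is cut to silyloxyfuran 4 and methacrolein 5, which brings in C3, C4, C5 and C15 as one commercial unit. The C13 oxygen is carried from 3-furanmethanol 1, because radical bromination of a C13 methyl would not spare the isopropenyl group. The aldol must be anti-selective and enantioselective. Diol 7 is differentiated by bromination of the primary alcohol (8) and silylation of C5 (9).

**Arm (17 ⇐ 16 ⇐ 15 ⇐ 14 ⇐ 11 ⇐ 10).** The C10–C14 and C1–C2 bonds are cut at the alkyne of but-3-yn-1-ol 10. Carboalumination with a formaldehyde quench sets the E trisubstituted alkene in one operation. The silyl ether of 11 and the 4-methoxybenzyl ether of 15 differentiate the chain ends, so that 16 can be oxidised to 17 at C8 only.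

## Roads not taken

Alternative 1: The cut is the C5–C10 σ bond of a decalin precursor, opened by a Wharton fragmentation. In the forward step KOtBu would form a C5 alkoxide, the C5–C10 bond would break anti-periplanar to a C1 sulfonate, and the ten-membered ketone A1 would appear with the E C1=C10 alkene set stereospecifically.
- Merits: the ring is revealed by fragmentation, with no entropic penalty and with good precedent for germacrane skeletons. In certainty of ring formation and of the E geometry this road is better than the chosen one.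
- Weak points: compound A1 is far from 33. Its C5 ketone, conjugated with C3=C4, must be reduced 1,2 and from the correct face. C13 must be added to a lactone enolate in a molecule holding other carbonyls. The C2 silyl ether must become the ketone and the C8 benzyl-type ether the angelate. The decalin also needs stereocentres at C1, C5 and C10 that are then destroyed.
- Comparison: the chosen plan sets against the safer ring opening a much shorter sequence in which the lactone, the angelate and the C5 configuration are in place before the ring closes, and in which only three steps follow.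

Alternative 2: The cuts are C7–C11 and C11=C13 of the lactone, and the key step would deliver the α-methylene trans-lactone A2, which carries free C5 and C8 hydroxyls and an E-iodoalkene arm. Carbons C5 to C9 of A2 would be taken from the chiral pool, from D-ribose A3. In the forward step NaH would turn a phosphonoacetate on O5 into a C11 carbanion that opens a C7,C8 cyclic sulfate at C7 with inversion. Horner–Wadsworth–Emmons reaction with formaldehyde would add C13, and acyl migration from O5 to O6 on acidic work-up would close the lactone.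
- Merits: C6, C7 and C8 come from the sugar A3 with an invertive, stereospecific C–C bond formation. This is more secure than a catalyst-controlled aldol followed by a diastereoselective allylation.
- Weak points: in A2, C5 is a primary carbinol, so the C5 stereocentre and the C3–C4 unit are still missing and would need an addition under uncertain 1,2-induction. The ten-membered ring is not addressed; a separate macrocyclisation through the iodoalkene is still required. Starting from the pentose A3 also costs many protecting-group steps.
- Comparison: the chosen plan concedes the stronger stereochemical pedigree of C6–C8. It sets against it two C–C bond formations that create all four stereocentres and a ring closure that is part of the same design.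

Alternative 3: The cuts are C1–C2 and C2–C3, with carbon monoxide as C2, in a carbonylative Stille macrocyclisation. Zerovalent palladium (from Pd2(dba)3 and AsPh3) under CO would join a Z-alkenyl iodide at C3 and an E-alkenylstannane at C1 and give A4, the C5 triethylsilyl ether of 33.
- Merits: both alkene geometries are fixed beforehand and transferred stereospecifically, and the dienone appears in its final oxidation state, so that A4 is one deprotection from 33. On the Z geometry of C3=C4 and on endgame length this road is better than the chosen plan.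
- Weak points: the ring must close directly to the strained planar dienone of A4. Direct coupling without CO insertion (a nine-membered diene) and oligomerisation compete. The stannane and iodide must survive allylation and angeloylation, and palladium hydride or tin species endanger the methylene lactone.
- Comparison: the chosen plan closes the ring to an sp3-rich bridged isoxazoline in an irreversible pericyclic step and creates the strained dienone only afterwards. It avoids tin and uses methacrolein as the C3–C5 unit. In exchange it accepts an elimination whose geometry is not guaranteed.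

Key step: step 16

Remark on the chemistry: the configuration at C4 created in step 16 cannot be predicted reliably and is irrelevant because C4 becomes sp2 in step 18; the 4R epimer is drawn for 28–31.

Remark on the chemistry: the cinchona-derived catalyst of step 3 is written in the quinidine series on the assumption that this series gives the (5R,6S) aldol; should the sense be opposite, the quinine-derived pseudoenantiomer is used.

## Route

Step 1
Reactants: 1 3-furanmethanol
Product: 3 3-(hydroxymethyl)furan-2(5H)-one, via dilithium furyl(trimethoxy)borate 2 (not isolated)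
Conditions: n-BuLi (2.2 equiv), THF, −78 → 0 °C; B(OMe)3, −78 °C → rt; 30% H2O2, AcOH, 0 °C → rt
Reagents that add atoms: hydrogen peroxide, OO (carbonyl oxygen of 3); trimethyl borate, COB(OC)OC (boron and methoxy groups of 2 only); n-butyllithium, [Li]CCCC (lithium of 2 only)
Why: Alkoxide-directed lithiation of 3-furanmethanol occurs at C2, between the ring oxygen and the CH2OLi group, and oxidation of the furyl borate 2 gives the 2-hydroxyfuran, which tautomerises to the butenolide (furan lithiation–boration–oxidation). The carbonyl therefore lands next to the hydroxymethyl-bearing carbon, as C12, C11 and C13 require.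

Step 2
Reactants: 3 3-(hydroxymethyl)furan-2(5H)-one
Product: 4 trimethyl{[2-(trimethylsilyloxy)furan-3-yl]methoxy}silane
Conditions: TMSOTf (2.3 equiv), Et3N, CH2Cl2, 0 °C; used without chromatography
Reagents that add atoms: trimethylsilyl triflate, C[Si](C)(C)OS(=O)(=O)C(F)(F)F
Why: Silyl triflate and triethylamine silylate the primary alcohol and convert the butenolide into its 2-silyloxyfuran by soft γ-enolisation, the standard entry to vinylogous Mukaiyama donors.

Step 3
Reactants: 4 trimethyl{[2-(trimethylsilyloxy)furan-3-yl]methoxy}silane; 5 methacrolein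
Product: 7 (5S)-5-[(1R)-1-hydroxy-2-methylprop-2-en-1-yl]-3-(hydroxymethyl)furan-2(5H)-one, via bis(trimethylsilyl) aldol 6 (not isolated)
Conditions: quinidine-derived 9-amino-9-deoxy-epi 3,5-bis(trifluoromethyl)phenyl thiourea·CF3CO2H (10 mol %), Et2O, −20 °C; then 1 M HCl, THF, 0 °C
Reagents that add atoms: none
Why: Catalytic enantioselective vinylogous Mukaiyama aldol reaction: the thiourea–ammonium carboxylate salt binds the aldehyde by hydrogen bonding while its carboxylate activates the silyl dienol ether, and this catalyst class is anti-selective with 2-silyloxyfurans, which is the O5/O6 relationship required. C5 (R) and C6 (S) are both set by the catalyst, and aqueous acid then removes both trimethylsilyl groups of 6.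

Step 4
Reactants: 7 (5S)-5-[(1R)-1-hydroxy-2-methylprop-2-en-1-yl]-3-(hydroxymethyl)furan-2(5H)-one
Product: 8 (5S)-3-(bromomethyl)-5-[(1R)-1-hydroxy-2-methylprop-2-en-1-yl]furan-2(5H)-one
Conditions: CBr4 (1.05 equiv), PPh3 (1.05 equiv), CH2Cl2, −30 → 0 °C
Reagents that add atoms: carbon tetrabromide, BrC(Br)(Br)Br
Why: Appel bromination; the primary allylic alcohol forms its alkoxyphosphonium salt far faster than the hindered secondary C5 carbinol, so one equivalent of reagent in the cold should brominate C13 only. O5 cannot cyclise onto C13 because C13 and C6 are trans across the ring alkene.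

Step 5
Reactants: 8 (5S)-3-(bromomethyl)-5-[(1R)-1-hydroxy-2-methylprop-2-en-1-yl]furan-2(5H)-one
Product: 9 (5S)-3-(bromomethyl)-5-[(1R)-1-(tert-butyldimethylsilyloxy)-2-methylprop-2-en-1-yl]furan-2(5H)-one
Conditions: TBSOTf, 2,6-lutidine, CH2Cl2, −78 °C
Reagents that add atoms: tert-butyldimethylsilyl triflate, CC(C)(C)[Si](C)(C)OS(=O)(=O)C(F)(F)F
Why: Silylation of a hindered secondary alcohol with the silyl triflate; 2,6-lutidine at −78 °C is too hindered a nucleophile to displace the allylic bromide.

Step 6
Reactants: 10 but-3-yn-1-ol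
Product: 11 (but-3-yn-1-yloxy)(tert-butyl)dimethylsilane
Conditions: TBSCl, imidazole, CH2Cl2, rt
Reagents that add atoms: tert-butyldimethylsilyl chloride, CC(C)(C)[Si](C)(C)Cl
Why: Routine silylation that marks the future C8 end of the chain, so that the two hydroxyls present after step 7 can be told apart.

Step 7
Reactants: 11 (but-3-yn-1-yloxy)(tert-butyl)dimethylsilane
Product: 14 (E)-5-(tert-butyldimethylsilyloxy)-3-methylpent-2-en-1-ol, via alkenyldimethylalane 12 (not isolated), via lithium alkenylaluminate 13 (not isolated)
Conditions: AlMe3 (2.5 equiv), Cp2ZrCl2 (0.25 equiv), CH2Cl2, 0 °C → rt; n-BuLi, hexane/THF, −30 °C; (CH2O)n, rt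
Reagents that add atoms: trimethylaluminium, C[Al](C)C (C14 methyl); formaldehyde from paraformaldehyde, C=O (C2 and its oxygen); n-butyllithium, [Li]CCCC (butyl and lithium of 13 only)
Why: Negishi zirconium-catalysed carboalumination: methyl and aluminium add syn across the terminal alkyne with methyl on the internal carbon, which installs C14 and fixes the E geometry of the future C1=C10 alkene. The derived aluminate 13 adds to formaldehyde with retention of geometry and brings in C2.

Step 8
Reactants: 14 (E)-5-(tert-butyldimethylsilyloxy)-3-methylpent-2-en-1-ol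
Product: 15 tert-butyl{[(E)-5-(4-methoxybenzyloxy)-3-methylpent-3-en-1-yl]oxy}dimethylsilane
Conditions: NaH, 4-methoxybenzyl chloride, Bu4NI (cat.), THF/DMF, 0 °C → rt
Reagents that add atoms: 4-methoxybenzyl chloride, COc1ccc(CCl)cc1
Why: Williamson etherification; a 4-methoxybenzyl ether is chosen for O2 because it can later be removed oxidatively without touching silyl ethers, esters or the lactone.

Step 9
Reactants: 15 tert-butyl{[(E)-5-(4-methoxybenzyloxy)-3-methylpent-3-en-1-yl]oxy}dimethylsilane
Product: 16 (E)-5-(4-methoxybenzyloxy)-3-methylpent-3-en-1-ol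
Conditions: Bu4NF, THF, 0 °C → rt
Reagents that add atoms: none
Why: Fluoride cleaves the primary silyl ether; the benzyl-type ether and the alkene are inert.

Step 10
Reactants: 16 (E)-5-(4-methoxybenzyloxy)-3-methylpent-3-en-1-ol
Product: 17 (E)-5-(4-methoxybenzyloxy)-3-methylpent-3-enal
Conditions: Dess–Martin periodinane, NaHCO3, CH2Cl2, 0 °C; used at once
Reagents that add atoms: none
Why: Dess–Martin oxidation under buffered, non-basic conditions gives the β,γ-unsaturated aldehyde without moving the alkene into conjugation.

Step 11
Reactants: 9 (5S)-3-(bromomethyl)-5-[(1R)-1-(tert-butyldimethylsilyloxy)-2-methylprop-2-en-1-yl]furan-2(5H)-one; 17 (E)-5-(4-methoxybenzyloxy)-3-methylpent-3-enal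
Product: 19 (4R,5S)-5-[(1R)-1-(tert-butyldimethylsilyloxy)-2-methylprop-2-en-1-yl]-4-[(1S,3E)-1-hydroxy-5-(4-methoxybenzyloxy)-3-methylpent-3-en-1-yl]-3-methylideneoxolan-2-one, via allylzinc bromide 18 (not isolated)
Conditions: Zn dust, THF/sat. aq NH4Cl, 0 °C → rt
Reagents that add atoms: zinc, [Zn] (in 18 only)
Why: Zinc Barbier allylation: allylzinc 18 reacts at its γ-carbon C7 (SE2′) through a six-membered chair transition state and unveils the exocyclic methylene. C7 is set by approach of the aldehyde anti to the C6 side chain (6,7-trans), and C8 by the ring-locked E geometry of the allyl unit with the aldehyde substituent equatorial (7,8-anti, 8S). The aqueous NH4Cl medium protonates the zinc alkoxide at once, which should prevent lactone migration to O8.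

Step 12
Reactants: 19 (4R,5S)-5-[(1R)-1-(tert-butyldimethylsilyloxy)-2-methylprop-2-en-1-yl]-4-[(1S,3E)-1-hydroxy-5-(4-methoxybenzyloxy)-3-methylpent-3-en-1-yl]-3-methylideneoxolan-2-one; 20 angelic acid
Product: 22 (1S,3E)-1-[(2S,3R)-2-[(1R)-1-(tert-butyldimethylsilyloxy)-2-methylprop-2-en-1-yl]-4-methylidene-5-oxooxolan-3-yl]-5-(4-methoxybenzyloxy)-3-methylpent-3-en-1-yl (Z)-2-methylbut-2-enoate, via angelic trichlorobenzoic anhydride 21 (not isolated)
Conditions: 20, 2,4,6-trichlorobenzoyl chloride, Et3N, toluene, rt; then 19, 80 °C (no DMAP)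
Reagents that add atoms: 2,4,6-trichlorobenzoyl chloride, O=C(Cl)c1c(Cl)cc(Cl)cc1Cl (in 21 only)
Why: Yamaguchi-type esterification: mixed anhydride 21 acylates the hindered C8 alcohol at the angeloyl carbonyl, and leaving out nucleophilic catalysts is the established way to avoid isomerisation of the angelate to the tiglate.

Step 13
Reactants: 22 (1S,3E)-1-[(2S,3R)-2-[(1R)-1-(tert-butyldimethylsilyloxy)-2-methylprop-2-en-1-yl]-4-methylidene-5-oxooxolan-3-yl]-5-(4-methoxybenzyloxy)-3-methylpent-3-en-1-yl (Z)-2-methylbut-2-enoate
Product: 23 (1S,3E)-1-[(2S,3R)-2-[(1R)-1-(tert-butyldimethylsilyloxy)-2-methylprop-2-en-1-yl]-4-methylidene-5-oxooxolan-3-yl]-5-hydroxy-3-methylpent-3-en-1-yl (Z)-2-methylbut-2-enoate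
Conditions: DDQ, CH2Cl2/pH 7 phosphate buffer, 0 °C
Reagents that add atoms: none
Why: Oxidative cleavage of the 4-methoxybenzyl ether by DDQ (hydride abstraction, hydrolysis of the oxocarbenium ion); the silyl ether, esters and alkenes are inert under buffered conditions. Any over-oxidation gives 24, the product of the next step.

Step 14
Reactants: 23 (1S,3E)-1-[(2S,3R)-2-[(1R)-1-(tert-butyldimethylsilyloxy)-2-methylprop-2-en-1-yl]-4-methylidene-5-oxooxolan-3-yl]-5-hydroxy-3-methylpent-3-en-1-yl (Z)-2-methylbut-2-enoate
Product: 24 (1S,3E)-1-[(2S,3R)-2-[(1R)-1-(tert-butyldimethylsilyloxy)-2-methylprop-2-en-1-yl]-4-methylidene-5-oxooxolan-3-yl]-3-methyl-5-oxopent-3-en-1-yl (Z)-2-methylbut-2-enoate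
Conditions: MnO2, CH2Cl2, rt
Reagents that add atoms: none
Why: MnO2 oxidises only the allylic alcohol and keeps the E geometry; no base or nucleophile is present that could touch the methylene lactone or the angelate.

Step 15
Reactants: 24 (1S,3E)-1-[(2S,3R)-2-[(1R)-1-(tert-butyldimethylsilyloxy)-2-methylprop-2-en-1-yl]-4-methylidene-5-oxooxolan-3-yl]-3-methyl-5-oxopent-3-en-1-yl (Z)-2-methylbut-2-enoate
Product: 25 (1S,3E,5E)-1-[(2S,3R)-2-[(1R)-1-(tert-butyldimethylsilyloxy)-2-methylprop-2-en-1-yl]-4-methylidene-5-oxooxolan-3-yl]-5-(hydroxyimino)-3-methylpent-3-en-1-yl (Z)-2-methylbut-2-enoate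
Conditions: NH2OH·HCl (1.1 equiv), NaOAc, EtOH/H2O, 0 °C
Reagents that add atoms: hydroxylamine hydrochloride, NO.Cl
Why: Oxime condensation under acetate buffer; addition of hydroxylamine to the aldehyde is much faster than conjugate addition to the methylene lactone when about one equivalent is used cold. Both oxime geometries lead to the same nitrile oxide.

Step 16
Reactants: 25 (1S,3E,5E)-1-[(2S,3R)-2-[(1R)-1-(tert-butyldimethylsilyloxy)-2-methylprop-2-en-1-yl]-4-methylidene-5-oxooxolan-3-yl]-5-(hydroxyimino)-3-methylpent-3-en-1-yl (Z)-2-methylbut-2-enoate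
Product: 28 (4R,5S,6S,7R,8S)-8-angeloyloxy-5-(tert-butyldimethylsilyloxy)germacra-1(10)E,11(13)-dien-6,12-olide bridged from C2 to C4 by a C2=N–O–C4 isoxazoline, via hydroximoyl chloride 26 (not isolated), via nitrile oxide 27 (not isolated)
Conditions: aq NaOCl, CH2Cl2, 0 °C → rt; 25 added by syringe pump to about 1 mM
Reagents that add atoms: sodium hypochlorite, [Na+].[O-]Cl (chlorine of 26 only)
Why: Proposed new method: hypochlorite chlorinates the aldoxime to 26, loss of HCl gives the conjugated nitrile oxide 27, and 27 adds in a concerted suprafacial (3+2) manner across the isopropenyl group, its carbon bonding to the CH2 terminus C3 and its oxygen to the methyl-bearing C4. The closest known reaction type is the intramolecular nitrile oxide–alkene cycloaddition that closes macrocycles and larger medium rings in the bridged sense, with later unmasking of the isoxazoline; a ten-membered carbocycle of this substitution has not been closed in this way. The ten-membered carbocycle closes through the C2–C3 bond in the endo mode (both alkene carbons end inside the large ring). The five-membered isoxazoline closes through O–C4 in the same event, giving a bicyclo[7.2.1] framework in which N–O bridges C2 and C4. The new stereocentre C4 is set by the face of the isopropenyl group that the tether can reach, which the C5 and C6 stereocentres govern, and either outcome is acceptable because C4 becomes sp2 in step 18. The step needs oxygen-to-C4 regiochemistry, which follows from the intrinsic preference of nitrile oxides to place oxygen on the substituted carbon of a 1,1-disubstituted alkene and from the fact that the reverse sense would need a nine-membered ring. It also needs the isopropenyl group to win over the methylene lactone and over dimerisation to the furoxan: the lactone alkene is out of reach within the molecule (an eight-membered ring enclosing the E alkene would be required), and slow addition at high dilution suppresses the bimolecular paths.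

Step 17
Reactants: 28 (4R,5S,6S,7R,8S)-8-angeloyloxy-5-(tert-butyldimethylsilyloxy)germacra-1(10)E,11(13)-dien-6,12-olide bridged from C2 to C4 by a C2=N–O–C4 isoxazoline
Product: 30 (4R,5S,6S,7R,8S)-8-angeloyloxy-5-(tert-butyldimethylsilyloxy)-4-hydroxy-2-oxogermacra-1(10)E,11(13)-dien-6,12-olide, via hydroxy imine 29 (not isolated)
Conditions: Mo(CO)6, MeCN/H2O (15:1), 75 °C
Reagents that add atoms: water, O
Why: Mo(CO)6 cleaves the N–O bond reductively in wet acetonitrile and the β-hydroxy imine 29 hydrolyses in the same pot to the ketone (isoxazoline unmasking to an aldol); alkenes, esters and the silyl ether are not reduced.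

Step 18
Reactants: 30 (4R,5S,6S,7R,8S)-8-angeloyloxy-5-(tert-butyldimethylsilyloxy)-4-hydroxy-2-oxogermacra-1(10)E,11(13)-dien-6,12-olide
Product: 32 (5R,6S,7R,8S)-8-angeloyloxy-5-(tert-butyldimethylsilyloxy)-2-oxogermacra-1(10)E,3Z,11(13)-trien-6,12-olide, via tertiary mesylate 31 (not isolated)
Conditions: MsCl, Et3N, CH2Cl2, −20 → 20 °C
Reagents that add atoms: methanesulfonyl chloride, CS(=O)(=O)Cl (in 31 only)
Why: Sulfene-type mesylation of the tertiary C4 alcohol and E1cB loss of mesylate through the C3 enolate place the new alkene in conjugation with the C2 ketone. The Z (ring-cis) geometry is expected because a second trans alkene flanking the ketone in the ten-membered ring is more strained; this is the least secure point of the endgame.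

Step 19
Reactants: 32 (5R,6S,7R,8S)-8-angeloyloxy-5-(tert-butyldimethylsilyloxy)-2-oxogermacra-1(10)E,3Z,11(13)-trien-6,12-olide
Product: 33 CNP0230565.9, (5R,6S,7R,8S)-8-angeloyloxy-5-hydroxy-2-oxogermacra-1(10)E,3Z,11(13)-trien-6,12-olide
Conditions: HF·pyridine, pyridine, THF, 0 °C → rt
Reagents that add atoms: none
Why: Buffered HF·pyridine removes the secondary silyl ether without base, which the dienone, the methylene lactone and the angelate would not tolerate.

## Compound list

1 | 3-furanmethanol | OCc1ccoc1 | starting material
2 | dilithium trimethoxy[3-(oxidomethyl)furan-2-yl]borate | [Li+].[Li+].CO[B-](OC)(OC)c1occc1C[O-] | intermediate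
3 | 3-(hydroxymethyl)furan-2(5H)-one | O=C1OCC=C1CO | intermediate
4 | trimethyl{[2-(trimethylsilyloxy)furan-3-yl]methoxy}silane | C[Si](C)(C)OCc1ccoc1O[Si](C)(C)C | intermediate
5 | methacrolein | CC(=C)C=O | starting material
6 | (5S)-5-[(1R)-2-methyl-1-(trimethylsilyloxy)prop-2-en-1-yl]-3-[(trimethylsilyloxy)methyl]furan-2(5H)-one | C=C(C)[C@@H](O[Si](C)(C)C)[C@H]1OC(=O)C(CO[Si](C)(C)C)=C1 | intermediate
7 | (5S)-5-[(1R)-1-hydroxy-2-methylprop-2-en-1-yl]-3-(hydroxymethyl)furan-2(5H)-one | C=C(C)[C@@H](O)[C@H]1OC(=O)C(CO)=C1 | intermediate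
8 | (5S)-3-(bromomethyl)-5-[(1R)-1-hydroxy-2-methylprop-2-en-1-yl]furan-2(5H)-one | C=C(C)[C@@H](O)[C@H]1OC(=O)C(CBr)=C1 | intermediate
9 | (5S)-3-(bromomethyl)-5-[(1R)-1-(tert-butyldimethylsilyloxy)-2-methylprop-2-en-1-yl]furan-2(5H)-one | C=C(C)[C@@H](O[Si](C)(C)C(C)(C)C)[C@H]1OC(=O)C(CBr)=C1 | intermediate
10 | but-3-yn-1-ol | C#CCCO | starting material
11 | (but-3-yn-1-yloxy)(tert-butyl)dimethylsilane | C#CCCO[Si](C)(C)C(C)(C)C | intermediate
12 | [(E)-4-(tert-butyldimethylsilyloxy)-2-methylbut-1-en-1-yl]dimethylalane | C[Al](C)/C=C(\C)CCO[Si](C)(C)C(C)(C)C | intermediate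
13 | lithium butyl[(E)-4-(tert-butyldimethylsilyloxy)-2-methylbut-1-en-1-yl]dimethylaluminate | [Li+].CCCC[Al-](C)(C)/C=C(\C)CCO[Si](C)(C)C(C)(C)C | intermediate
14 | (E)-5-(tert-butyldimethylsilyloxy)-3-methylpent-2-en-1-ol | OC/C=C(\C)CCO[Si](C)(C)C(C)(C)C | intermediate
15 | tert-butyl{[(E)-5-(4-methoxybenzyloxy)-3-methylpent-3-en-1-yl]oxy}dimethylsilane | COc1ccc(COC/C=C(\C)CCO[Si](C)(C)C(C)(C)C)cc1 | intermediate
16 | (E)-5-(4-methoxybenzyloxy)-3-methylpent-3-en-1-ol | COc1ccc(COC/C=C(\C)CCO)cc1 | intermediate
17 | (E)-5-(4-methoxybenzyloxy)-3-methylpent-3-enal | COc1ccc(COC/C=C(\C)CC=O)cc1 | intermediate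
18 | {[(5S)-5-[(1R)-1-(tert-butyldimethylsilyloxy)-2-methylprop-2-en-1-yl]-2-oxo-2,5-dihydrofuran-3-yl]methyl}zinc bromide | C=C(C)[C@@H](O[Si](C)(C)C(C)(C)C)[C@H]1OC(=O)C(C[Zn]Br)=C1 | intermediate
19 | (4R,5S)-5-[(1R)-1-(tert-butyldimethylsilyloxy)-2-methylprop-2-en-1-yl]-4-[(1S,3E)-1-hydroxy-5-(4-methoxybenzyloxy)-3-methylpent-3-en-1-yl]-3-methylideneoxolan-2-one | C=C1C(=O)O[C@H]([C@H](O[Si](C)(C)C(C)(C)C)C(C)=C)[C@H]1[C@@H](O)C/C(C)=C/COCc2ccc(OC)cc2 | intermediate
20 | angelic acid, (Z)-2-methylbut-2-enoic acid | C/C=C(/C)C(=O)O | starting material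
21 | (Z)-2-methylbut-2-enoic 2,4,6-trichlorobenzoic anhydride | C/C=C(/C)C(=O)OC(=O)c1c(Cl)cc(Cl)cc1Cl | intermediate
22 | (1S,3E)-1-[(2S,3R)-2-[(1R)-1-(tert-butyldimethylsilyloxy)-2-methylprop-2-en-1-yl]-4-methylidene-5-oxooxolan-3-yl]-5-(4-methoxybenzyloxy)-3-methylpent-3-en-1-yl (Z)-2-methylbut-2-enoate | C=C1C(=O)O[C@H]([C@H](O[Si](C)(C)C(C)(C)C)C(C)=C)[C@H]1[C@@H](OC(=O)/C(C)=C\C)C/C(C)=C/COCc2ccc(OC)cc2 | intermediate
23 | (1S,3E)-1-[(2S,3R)-2-[(1R)-1-(tert-butyldimethylsilyloxy)-2-methylprop-2-en-1-yl]-4-methylidene-5-oxooxolan-3-yl]-5-hydroxy-3-methylpent-3-en-1-yl (Z)-2-methylbut-2-enoate | C=C1C(=O)O[C@H]([C@H](O[Si](C)(C)C(C)(C)C)C(C)=C)[C@H]1[C@@H](OC(=O)/C(C)=C\C)C/C(C)=C/CO | intermediate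
24 | (1S,3E)-1-[(2S,3R)-2-[(1R)-1-(tert-butyldimethylsilyloxy)-2-methylprop-2-en-1-yl]-4-methylidene-5-oxooxolan-3-yl]-3-methyl-5-oxopent-3-en-1-yl (Z)-2-methylbut-2-enoate | C=C1C(=O)O[C@H]([C@H](O[Si](C)(C)C(C)(C)C)C(C)=C)[C@H]1[C@@H](OC(=O)/C(C)=C\C)C/C(C)=C/C=O | intermediate
25 | (1S,3E,5E)-1-[(2S,3R)-2-[(1R)-1-(tert-butyldimethylsilyloxy)-2-methylprop-2-en-1-yl]-4-methylidene-5-oxooxolan-3-yl]-5-(hydroxyimino)-3-methylpent-3-en-1-yl (Z)-2-methylbut-2-enoate, the seco oxime | C=C1C(=O)O[C@H]([C@H](O[Si](C)(C)C(C)(C)C)C(C)=C)[C@H]1[C@@H](OC(=O)/C(C)=C\C)C/C(C)=C/C=N/O | intermediate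
26 | (1S,3E,5Z)-1-[(2S,3R)-2-[(1R)-1-(tert-butyldimethylsilyloxy)-2-methylprop-2-en-1-yl]-4-methylidene-5-oxooxolan-3-yl]-5-chloro-5-(hydroxyimino)-3-methylpent-3-en-1-yl (Z)-2-methylbut-2-enoate | C=C1C(=O)O[C@H]([C@H](O[Si](C)(C)C(C)(C)C)C(C)=C)[C@H]1[C@@H](OC(=O)/C(C)=C\C)C/C(C)=C/C(/Cl)=N/O | intermediate
27 | (2E,5S)-5-[(2S,3R)-2-[(1R)-1-(tert-butyldimethylsilyloxy)-2-methylprop-2-en-1-yl]-4-methylidene-5-oxooxolan-3-yl]-3-methyl-5-[(Z)-2-methylbut-2-enoyloxy]pent-2-enenitrile oxide | C=C1C(=O)O[C@H]([C@H](O[Si](C)(C)C(C)(C)C)C(C)=C)[C@H]1[C@@H](OC(=O)/C(C)=C\C)C/C(C)=C/C#[N+][O-] | intermediate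
28 | (4R,5S,6S,7R,8S)-8-angeloyloxy-5-(tert-butyldimethylsilyloxy)germacra-1(10)E,11(13)-dien-6,12-olide bridged from C2 to C4 by a C2=N–O–C4 isoxazoline | C=C1C(=O)O[C@H]2[C@H]1[C@@H](OC(=O)/C(C)=C\C)C/C(C)=C/C3=NO[C@](C)(C3)[C@H]2O[Si](C)(C)C(C)(C)C | intermediate
29 | (4R,5S,6S,7R,8S)-8-angeloyloxy-5-(tert-butyldimethylsilyloxy)-4-hydroxy-2-iminogermacra-1(10)E,11(13)-dien-6,12-olide | C=C1C(=O)O[C@H]2[C@H]1[C@@H](OC(=O)/C(C)=C\C)C/C(C)=C/C(=N)C[C@@](C)(O)[C@H]2O[Si](C)(C)C(C)(C)C | intermediate
30 | (4R,5S,6S,7R,8S)-8-angeloyloxy-5-(tert-butyldimethylsilyloxy)-4-hydroxy-2-oxogermacra-1(10)E,11(13)-dien-6,12-olide | C=C1C(=O)O[C@H]2[C@H]1[C@@H](OC(=O)/C(C)=C\C)C/C(C)=C/C(=O)C[C@@](C)(O)[C@H]2O[Si](C)(C)C(C)(C)C | intermediate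
31 | (4R,5S,6S,7R,8S)-8-angeloyloxy-5-(tert-butyldimethylsilyloxy)-4-(methanesulfonyloxy)-2-oxogermacra-1(10)E,11(13)-dien-6,12-olide | C=C1C(=O)O[C@H]2[C@H]1[C@@H](OC(=O)/C(C)=C\C)C/C(C)=C/C(=O)C[C@@](C)(OS(C)(=O)=O)[C@H]2O[Si](C)(C)C(C)(C)C | intermediate
32 | (5R,6S,7R,8S)-8-angeloyloxy-5-(tert-butyldimethylsilyloxy)-2-oxogermacra-1(10)E,3Z,11(13)-trien-6,12-olide | C=C1C(=O)O[C@H]2[C@H]1[C@@H](OC(=O)/C(C)=C\C)C/C(C)=C/C(=O)/C=C(/C)[C@H]2O[Si](C)(C)C(C)(C)C | intermediate
33 | CNP0230565.9, (5R,6S,7R,8S)-8-angeloyloxy-5-hydroxy-2-oxogermacra-1(10)E,3Z,11(13)-trien-6,12-olide | C=C1C(=O)O[C@H]2[C@H]1[C@@H](OC(=O)/C(C)=C\C)C/C(C)=C/C(=O)/C=C(/C)[C@H]2O | target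

## Step count and least certain steps

Total step count: 19. Longest linear sequence: 14 steps (steps 1–5 and 11–19, from 3-furanmethanol); the arm (steps 6–10) is a five-step branch.

**Step 16 (key step, Proposed new method).** The nitrile oxide may dimerise or add intermolecularly to the methylene lactone faster than it closes the ring, because the transition state must bend a linear dipole attached to an E alkene across a ten-membered ring. Chlorination of the electron-rich alkenes by hypochlorite is a second loss channel. The fallback uses known chemistry and closes the same ring by metathesis. It sets out from enal 24. Nozaki–Hiyama–Kishi vinylation (CrCl2, NiCl2 cat., vinyl bromide, DMF) gives the bis-allylic alcohol F1 as a mixture of C2 epimers. Dess–Martin oxidation gives the cross-conjugated vinyl ketone F2. Ring-closing metathesis between the vinyl ketone and the isopropenyl group (second-generation Hoveyda–Grubbs catalyst, dilute toluene, 80 °C) forms C3=C4 with loss of ethylene and comes back to the route at 32; the ring constraint favours the cis alkene.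

**Step 3.** Enantio- or diastereoselectivity may erode with a C3-substituted silyloxyfuran and a small α-branched enal, and conjugate addition to methacrolein may compete with 1,2-addition. The fallback replaces asymmetric catalysis by resolution and sets out from 4 and 5. A BF3·OEt2-promoted aldol at −78 °C with acidic work-up should give both diastereomers, from which the racemic anti diol F3 is separated by chromatography. Sharpless kinetic resolution (Ti(OiPr)4, D-(−)-diisopropyl tartrate, t-BuOOH, 4 Å sieves, CH2Cl2, −20 °C) should then epoxidise the (5S,6R) enantiomer to the erythro epoxy alcohol F4 and leave 7, where the route is rejoined.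

**Step 11.** Facial selectivity at the aldehyde may be incomplete if a boat transition state competes, giving the C8 epimer. Migration of the β,γ-alkene of 17 into conjugation and lactone migration to O8 are further risks. The fallback sets out from 9 and 17 as before and uses the C8 epimer of 19, the (8R) alcohol F5. Mitsunobu esterification of this alcohol with angelic acid 20 (PPh3, diisopropyl azodicarboxylate, toluene, 0 °C) inverts C8 while installing the angelate, so that both epimers converge on 22.

**Step 15.** Conjugate addition of hydroxylamine to the methylene lactone may compete with condensation at the hindered enal. The fallback avoids hydroxylamine by generating the same nitrile oxide from a nitro compound. It sets out from 23. Appel bromination (CBr4, PPh3) gives the allylic bromide F6. AgNO2 in ether gives the primary allylic nitro compound F7. Dehydration with phenyl isocyanate and catalytic Et3N at high dilution generates 27, which cyclises to 28, where the route is rejoined.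

**Step 18.** Elimination may give the ring-trans C3=C4 isomer, or proceed toward C15 or C5, or be overtaken by retro-aldol opening of the ring. The fallback corrects geometry under thermodynamic control after the fact. It sets out from 30: if the (3E) dienone F8 is the main product, it is isolated and equilibrated with catalytic iodine in CH2Cl2 under ambient light toward the less strained ring-cis isomer, and it comes back to the route at 32. The known weakness is that the C1=C10 alkene is exposed to the same equilibration.

## Further compounds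

F1 | step 16 | C2 vinyl carbinol from 24 (mixture of C2 epimers) | C=C1C(=O)O[C@H]([C@H](O[Si](C)(C)C(C)(C)C)C(C)=C)[C@H]1[C@@H](OC(=O)/C(C)=C\C)C/C(C)=C/C(O)C=C
F2 | step 16 | C2 vinyl ketone | C=C1C(=O)O[C@H]([C@H](O[Si](C)(C)C(C)(C)C)C(C)=C)[C@H]1[C@@H](OC(=O)/C(C)=C\C)C/C(C)=C/C(=O)C=C
F3 | step 3 | racemic anti-5-(1-hydroxy-2-methylprop-2-en-1-yl)-3-(hydroxymethyl)furan-2(5H)-one | C=C(C)[C@@H](O)[C@H]1OC(=O)C(CO)=C1.C=C(C)[C@H](O)[C@@H]1OC(=O)C(CO)=C1
F4 | step 3 | (5R)-5-{(R)-hydroxy[(2S)-2-methyloxiran-2-yl]methyl}-3-(hydroxymethyl)furan-2(5H)-one | C[C@]1(CO1)[C@H](O)[C@@H]2OC(=O)C(CO)=C2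
F5 | step 11 | (4R,5S)-5-[(1R)-1-(tert-butyldimethylsilyloxy)-2-methylprop-2-en-1-yl]-4-[(1R,3E)-1-hydroxy-5-(4-methoxybenzyloxy)-3-methylpent-3-en-1-yl]-3-methylideneoxolan-2-one | C=C1C(=O)O[C@H]([C@H](O[Si](C)(C)C(C)(C)C)C(C)=C)[C@H]1[C@H](O)C/C(C)=C/COCc2ccc(OC)cc2
F6 | step 15 | C2 allylic bromide from 23 | C=C1C(=O)O[C@H]([C@H](O[Si](C)(C)C(C)(C)C)C(C)=C)[C@H]1[C@@H](OC(=O)/C(C)=C\C)C/C(C)=C/CBr
F7 | step 15 | C2 primary allylic nitro compound | C=C1C(=O)O[C@H]([C@H](O[Si](C)(C)C(C)(C)C)C(C)=C)[C@H]1[C@@H](OC(=O)/C(C)=C\C)C/C(C)=C/C[N+](=O)[O-]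
F8 | step 18 | (3E) isomer of 32 | C=C1C(=O)O[C@H]2[C@H]1[C@@H](OC(=O)/C(C)=C\C)C/C(C)=C/C(=O)/C=C(\C)[C@H]2O[Si](C)(C)C(C)(C)C
A1 | alternative 1 | ten-membered C5 ketone, 1(10)E,3Z, C2 triethylsilyl ether, C8 4-methoxybenzyl ether, lactone lacking C13 | C1C(=O)O[C@H]2[C@H]1[C@@H](OCc3ccc(OC)cc3)C/C(C)=C/[C@@H](O[Si](CC)(CC)CC)/C=C(/C)C2=O
A2 | alternative 2 | (4R,5S)-5-(hydroxymethyl)-4-[(1S,3E)-1-hydroxy-4-iodo-3-methylbut-3-en-1-yl]-3-methylideneoxolan-2-one | C=C1C(=O)O[C@H](CO)[C@H]1[C@@H](O)C/C(C)=C/I
A3 | alternative 2 | D-ribose | O=C[C@H](O)[C@H](O)[C@H](O)CO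
A4 | alternative 3 | C5 triethylsilyl ether of 33 | C=C1C(=O)O[C@H]2[C@H]1[C@@H](OC(=O)/C(C)=C\C)C/C(C)=C/C(=O)/C=C(/C)[C@H]2O[Si](CC)(CC)CC
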